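The route rests on disconnecting the C4–C5 bond of the dihydropyran ring. The feature exploited is C3: besides C2 it bears two methylene carbons, ring C4 and the acetoxymethyl carbon, so both can come from one symmetric 1,3-diol held as a six-membered cyclic sulfate, which leaves the aryl-bearing C2 as the only stereocentre of the precursor. The enolate of a benzofuran-2-ylacetate ester hung on the C2 oxygen then opens the sulfate at one CH2: in one operation this forges C4–C5, closes the oxan-2-one ring and fixes C3 relative to C2, while the second arm remains a sulfate monoester destined to become the acetate.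

Key step: step 14

Remark on the chemistry: atom labels follow the target ring (O1, C2 aryl, C3 CH2OAc, C4, C5 benzofuranyl, C6) and TBS is tert-butyldimethylsilyl; the stereodescriptors were checked and are consistent, (R) at the carbinol carbon giving (2R,3S); the acetyl group is carried unprotected and, since i-Bu2AlH cannot spare it, is reduced with the lactone in step 16 and restored in step 17.

Step 1
Reactants: 1 2-bromo-1,4-dimethoxybenzene
Product: 2 1-(4-bromo-2,5-dimethoxyphenyl)ethan-1-one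
Conditions: AcCl, AlCl3, CH2Cl2, 0 °C to rt
Reagents that add atoms: acetyl chloride, CC(=O)Cl
Why: Friedel–Crafts acylation of an activated arene, the acylium ion entering para to bromine and ortho to a methoxy group, the least hindered activated position.

Step 2
Reactants: 2 1-(4-bromo-2,5-dimethoxyphenyl)ethan-1-one
Product: 3 1-(4-bromo-2,5-dihydroxyphenyl)ethan-1-one
Conditions: BBr3, CH2Cl2, −78 °C to rt; H2O
Reagents that add atoms: none
Why: Lewis-acid O-demethylation of both aryl methyl ethers by BBr3 through aryloxyboranes that are hydrolysed on work-up, the ketone and the aryl bromide being inert.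

Step 3
Reactants: 3 1-(4-bromo-2,5-dihydroxyphenyl)ethan-1-one; 4 but-3-yn-1-ol
Product: 6 1-[5-hydroxy-2-(2-hydroxyethyl)-1-benzofuran-6-yl]ethan-1-one, via alkynylphenol 5 (not isolated)
Conditions: PdCl2(PPh3)2 (cat.), CuI (cat.), Et3N, DMF, 70 °C, argon
Reagents that add atoms: none
Why: Sonogashira coupling at the C–Br bond activated by the para acetyl group gives an ortho-alkynylphenol that should cyclise in the same pot by metal-promoted 5-endo-dig hydroalkoxylation to the 2-substituted benzofuran, the other phenol having no neighbouring alkyne.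

Step 4
Reactants: 6 1-[5-hydroxy-2-(2-hydroxyethyl)-1-benzofuran-6-yl]ethan-1-one
Product: 8 1-[5-(TBSO)-2-(2-hydroxyethyl)-1-benzofuran-6-yl]ethan-1-one, via sodium phenoxide 7 (not isolated)
Conditions: NaH (1.0 equiv), THF, 0 °C; then TBSCl (1.05 equiv), 0 °C to rt
Reagents that add atoms: tert-butyldimethylsilyl chloride, CC(C)(C)[Si](C)(C)Cl
Why: Selective O-silylation, since one equivalent of NaH deprotonates only the phenol (about six pKa units more acidic than the primary alcohol) and the phenoxide is silylated far faster than a neutral alcohol in the absence of an amine catalyst.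

Step 5
Reactants: 8 1-[5-(TBSO)-2-(2-hydroxyethyl)-1-benzofuran-6-yl]ethan-1-one
Product: 10 2-[6-acetyl-5-(TBSO)-1-benzofuran-2-yl]acetic acid, via aldehyde 9 (not isolated)
Conditions: TEMPO (cat.), PhI(OAc)2 (2.2 equiv), MeCN/H2O (1:1), rt
Reagents that add atoms: water, O
Why: Oxoammonium (TEMPO) oxidation of the primary alcohol to the aldehyde and, through its hydrate, on to the carboxylic acid, under conditions that should leave the aryl silyl ether, the aryl ketone and the benzofuran untouched.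

Step 6
Reactants: 11 4-bromo-2-methoxyphenol
Product: 12 (4-bromo-2-methoxyphenoxy)(tert-butyl)dimethylsilane
Conditions: TBSCl, imidazole, DMF, rt
Reagents that add atoms: tert-butyldimethylsilyl chloride, CC(C)(C)[Si](C)(C)Cl
Why: Imidazole-promoted silylation of a phenol, a standard protection that makes the bromide fit for Grignard formation.

Step 7
Reactants: 13 (2,2-dimethyl-1,3-dioxan-5-yl)methanol
Product: 14 2,2-dimethyl-1,3-dioxane-5-carbaldehyde
Conditions: TEMPO (cat.), PhI(OAc)2 (1.1 equiv), CH2Cl2, rt; used crude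
Reagents that add atoms: none
Why: TEMPO/PhI(OAc)2 oxidation of a primary alcohol stops at the aldehyde under anhydrous conditions and is mild enough for the acetonide and the β-alkoxy aldehyde.

Step 8
Reactants: 12 (4-bromo-2-methoxyphenoxy)(tert-butyl)dimethylsilane; 14 2,2-dimethyl-1,3-dioxane-5-carbaldehyde
Product: 16 rac-[4-(TBSO)-3-methoxyphenyl](2,2-dimethyl-1,3-dioxan-5-yl)methanol, via aryl Grignard reagent 15 (not isolated)
Conditions: Mg, THF, reflux; then 14, THF, −78 to 0 °C; aq. NH4Cl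
Reagents that add atoms: none
Why: Grignard formation from the aryl bromide (the aryl silyl ether tolerates magnesium) and 1,2-addition to the aldehyde, the carbinol centre being formed as a racemate that is erased in the next step.

Step 9
Reactants: 16 rac-[4-(TBSO)-3-methoxyphenyl](2,2-dimethyl-1,3-dioxan-5-yl)methanol
Product: 17 [4-(TBSO)-3-methoxyphenyl](2,2-dimethyl-1,3-dioxan-5-yl)methanone
Conditions: Dess–Martin periodinane, NaHCO3, CH2Cl2, 0 °C to rt
Reagents that add atoms: none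
Why: Dess–Martin oxidation of a secondary benzylic alcohol under buffered, non-basic conditions, which avoids β-elimination of a ring oxygen from the ketone.

Step 10
Reactants: 17 [4-(TBSO)-3-methoxyphenyl](2,2-dimethyl-1,3-dioxan-5-yl)methanone
Product: 18 (R)-[4-(TBSO)-3-methoxyphenyl](2,2-dimethyl-1,3-dioxan-5-yl)methanol
Conditions: RuCl[(R,R)-TsDPEN](p-cymene) (2 mol %), HCO2H/Et3N (5:2), DMF, 40 °C
Reagents that add atoms: none
Why: Noyori asymmetric transfer hydrogenation of an aryl ketone, in which the (R,R)-TsDPEN ruthenium hydride attacks the face fixed by the aryl CH–π contact with the η6-arene and, by analogy with acetophenone, should give the (R)-carbinol that becomes C2.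

Step 11
Reactants: 10 2-[6-acetyl-5-(TBSO)-1-benzofuran-2-yl]acetic acid; 18 (R)-[4-(TBSO)-3-methoxyphenyl](2,2-dimethyl-1,3-dioxan-5-yl)methanol
Product: 19 (R)-[4-(TBSO)-3-methoxyphenyl](2,2-dimethyl-1,3-dioxan-5-yl)methyl 2-[6-acetyl-5-(TBSO)-1-benzofuran-2-yl]acetate
Conditions: DCC, DMAP (cat.), CH2Cl2, 0 °C to rt
Reagents that add atoms: none
Why: Steglich esterification acylates the carbinol oxygen without touching its C–O bond, so the (R) configuration is retained.

Step 12
Reactants: 19 (R)-[4-(TBSO)-3-methoxyphenyl](2,2-dimethyl-1,3-dioxan-5-yl)methyl 2-[6-acetyl-5-(TBSO)-1-benzofuran-2-yl]acetate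
Product: 20 (R)-1-[4-(TBSO)-3-methoxyphenyl]-3-hydroxy-2-(hydroxymethyl)propyl 2-[6-acetyl-5-(TBSO)-1-benzofuran-2-yl]acetate
Conditions: AcOH/THF/H2O (3:1:1), rt
Reagents that add atoms: none
Why: Acid-catalysed hydrolysis of the 1,3-dioxane acetonide, which is far more labile than the aryl silyl ethers and the ester in aqueous acetic acid at room temperature.

Step 13
Reactants: 20 (R)-1-[4-(TBSO)-3-methoxyphenyl]-3-hydroxy-2-(hydroxymethyl)propyl 2-[6-acetyl-5-(TBSO)-1-benzofuran-2-yl]acetate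
Product: 22 (R)-[4-(TBSO)-3-methoxyphenyl](2,2-dioxo-1,3,2-dioxathian-5-yl)methyl 2-[6-acetyl-5-(TBSO)-1-benzofuran-2-yl]acetate, via cyclic sulfite 21 (not isolated)
Conditions: SOCl2, pyridine, CH2Cl2, 0 °C; then RuCl3 hydrate (0.5 mol %), NaIO4 (1.2 equiv), MeCN/H2O, 0 °C, 10 min, i-PrOH quench
Reagents that add atoms: thionyl chloride, O=S(Cl)Cl; sodium periodate, [Na+].[O-]I(=O)(=O)=O
Why: Two-stage cyclic sulfate synthesis from a 1,3-diol, ring closure with SOCl2 to the six-membered cyclic sulfite followed by oxidation at sulfur by catalytic RuO4 (from RuCl3 and NaIO4), run cold and briefly with little excess periodate to spare the benzofuran.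

Step 14
Reactants: 22 (R)-[4-(TBSO)-3-methoxyphenyl](2,2-dioxo-1,3,2-dioxathian-5-yl)methyl 2-[6-acetyl-5-(TBSO)-1-benzofuran-2-yl]acetate
Product: 24 sodium [(2R,3S)-5-[6-acetyl-5-(TBSO)-1-benzofuran-2-yl]-2-[4-(TBSO)-3-methoxyphenyl]-6-oxooxan-3-yl]methyl sulfate (both C5 epimers), via sodium enolate 23 (not isolated)
Conditions: NaN(SiMe3)2 (1.05 equiv), THF (0.01 M), −78 to 0 °C
Reagents that add atoms: sodium bis(trimethylsilyl)amide, C[Si](C)(C)[N-][Si](C)(C)C.[Na+]
Why: NaN(SiMe3)2 removes the proton flanked by the ester carbonyl and benzofuran C2 (several pKa units more acidic than the acetyl CH3, so one equivalent should give enolate 23 only), and the enolate carbon, the future C5, displaces one C–O bond of the cyclic sulfate by intramolecular SN2 attack at a CH2 carbon, forming C4–C5. The closest known reaction type is the intramolecular C-alkylation of an ester enolate by a 1,3-diol cyclic sulfate to give a lactone. The oxan-2-one ring closes in a 6-exo-tet mode with the enolate double bond inside the forming ring (enolendo) and the sulfate oxygen leaving outside it. The new stereocentre C3 arises from the choice between the two diastereotopic CH2–O carbons and is controlled by C2: with the CH(O)Ar group equatorial on the dioxathiane chair, backside attack needs a boat-like lactone transition state, and only attack on the arm leading to the 2,3-trans product lets the aryl group point outward while the unreacting CH2–O carbon points away from the enolate. The step needs C- over O-alkylation and ring closure over intermolecular alkylation, which tight sodium–oxygen ion pairing in THF, the soft benzylic-type enolate carbon and high dilution should secure, and the centre formed at C5 is of no consequence because it becomes sp2 later. The alkyl sulfate anion left on the other arm is a poor leaving group and cannot be displaced a second time.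

Step 15
Reactants: 24 sodium [(2R,3S)-5-[6-acetyl-5-(TBSO)-1-benzofuran-2-yl]-2-[4-(TBSO)-3-methoxyphenyl]-6-oxooxan-3-yl]methyl sulfate
Product: 25 (5S,6R)-3-[6-acetyl-5-(TBSO)-1-benzofuran-2-yl]-5-(hydroxymethyl)-6-[4-(TBSO)-3-methoxyphenyl]oxan-2-one
Conditions: conc. H2SO4 (cat.), H2O (1.5 equiv), THF, rt; then NaHCO3
Reagents that add atoms: none
Why: Acid-catalysed hydrolysis of the alkyl sulfate monoester (S–O cleavage) with little water should free the primary alcohol without opening the lactone or ionising the benzylic C2–O bond.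

Step 16
Reactants: 25 (5S,6R)-3-[6-acetyl-5-(TBSO)-1-benzofuran-2-yl]-5-(hydroxymethyl)-6-[4-(TBSO)-3-methoxyphenyl]oxan-2-one
Product: 26 (5S,6R)-3-[6-(1-hydroxyethyl)-5-(TBSO)-1-benzofuran-2-yl]-5-(hydroxymethyl)-6-[4-(TBSO)-3-methoxyphenyl]oxan-2-ol (stereoisomer mixture at the lactol carbon, the adjacent carbon and the carbinol)
Conditions: i-Bu2AlH (4 equiv), CH2Cl2, −78 °C; EtOAc, then aq. KNaC4H4O6, 0 °C
Reagents that add atoms: none
Why: i-Bu2AlH reduction at −78 °C stops at the lactol because the tetrahedral aluminium alkoxide is stable at that temperature, while the aryl methyl ketone is deliberately reduced to the carbinol in the same operation and C2 and C3 are untouched.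

Step 17
Reactants: 26 (5S,6R)-3-[6-(1-hydroxyethyl)-5-(TBSO)-1-benzofuran-2-yl]-5-(hydroxymethyl)-6-[4-(TBSO)-3-methoxyphenyl]oxan-2-ol
Product: 27 (5S,6R)-3-[6-acetyl-5-(TBSO)-1-benzofuran-2-yl]-5-(hydroxymethyl)-6-[4-(TBSO)-3-methoxyphenyl]oxan-2-ol
Conditions: activated MnO2 (20 equiv), CH2Cl2, rt
Reagents that add atoms: none
Why: MnO2 oxidation is selective for the benzylic carbinol, which returns to the aryl ketone, the lactol and the primary alcohol being neither benzylic nor allylic.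

Step 18
Reactants: 27 (5S,6R)-3-[6-acetyl-5-(TBSO)-1-benzofuran-2-yl]-5-(hydroxymethyl)-6-[4-(TBSO)-3-methoxyphenyl]oxan-2-ol
Product: 28 [(2R,3S)-6-acetoxy-5-[6-acetyl-5-(TBSO)-1-benzofuran-2-yl]-2-[4-(TBSO)-3-methoxyphenyl]oxan-3-yl]methyl acetate
Conditions: Ac2O, pyridine, DMAP (cat.), CH2Cl2, 0 °C to rt
Reagents that add atoms: acetic anhydride, CC(=O)OC(C)=O
Why: DMAP-catalysed acetylation of the lactol hydroxyl and the primary alcohol gives the anomeric acetate needed for elimination and the acetate ester of the target.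

Step 19
Reactants: 28 [(2R,3S)-6-acetoxy-5-[6-acetyl-5-(TBSO)-1-benzofuran-2-yl]-2-[4-(TBSO)-3-methoxyphenyl]oxan-3-yl]methyl acetate
Product: 30 [(2R,3S)-5-[6-acetyl-5-(TBSO)-1-benzofuran-2-yl]-2-[4-(TBSO)-3-methoxyphenyl]-3,4-dihydro-2H-pyran-3-yl]methyl acetate, via silyl enol ether 29 (not isolated)
Conditions: Me3SiOTf (2.5 equiv), i-Pr2NEt (4 equiv), CH2Cl2, −78 to 0 °C; then 5% aq. citric acid, THF, 0 °C
Reagents that add atoms: none
Why: Lewis-acid ionisation of the anomeric acetate to the oxocarbenium ion and loss of the benzylic C5 proton to the amine (E1-type conversion of an acetal into an enol ether) should give the conjugated C5=C6 enol ether, the acetyl group being silylated to its enol ether in passing and released by the mildly acidic work-up.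

Step 20
Reactants: 30 [(2R,3S)-5-[6-acetyl-5-(TBSO)-1-benzofuran-2-yl]-2-[4-(TBSO)-3-methoxyphenyl]-3,4-dihydro-2H-pyran-3-yl]methyl acetate
Product: 31 propolis-benzofuran A
Conditions: Bu4NF (2.5 equiv), AcOH (3 equiv), THF, 0 °C
Reagents that add atoms: none
Why: Fluoride cleavage of both aryl silyl ethers, buffered with acetic acid so that the phenols stay protonated and neither acetate migration nor opening of the para-hydroxybenzyl vinyl ether is expected.

Compound list
1 | 2-bromo-1,4-dimethoxybenzene | COc1ccc(OC)c(Br)c1 | starting material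
2 | 1-(4-bromo-2,5-dimethoxyphenyl)ethan-1-one | CC(=O)c1cc(OC)c(Br)cc1OC | intermediate
3 | 1-(4-bromo-2,5-dihydroxyphenyl)ethan-1-one | CC(=O)c1cc(O)c(Br)cc1O | intermediate
4 | but-3-yn-1-ol | C#CCCO | starting material
5 | 1-[2,5-dihydroxy-4-(4-hydroxybut-1-yn-1-yl)phenyl]ethan-1-one (formed in the flask) | CC(=O)c1cc(O)c(C#CCCO)cc1O | intermediate
6 | 1-[5-hydroxy-2-(2-hydroxyethyl)-1-benzofuran-6-yl]ethan-1-one | CC(=O)c1cc2oc(CCO)cc2cc1O | intermediate
7 | sodium 6-acetyl-2-(2-hydroxyethyl)-1-benzofuran-5-olate (formed in the flask) | CC(=O)c1cc2oc(CCO)cc2cc1[O-].[Na+] | intermediate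
8 | 1-[5-(tert-butyldimethylsilyloxy)-2-(2-hydroxyethyl)-1-benzofuran-6-yl]ethan-1-one | CC(=O)c1cc2oc(CCO)cc2cc1O[Si](C)(C)C(C)(C)C | intermediate
9 | 2-[6-acetyl-5-(tert-butyldimethylsilyloxy)-1-benzofuran-2-yl]acetaldehyde (formed in the flask) | CC(=O)c1cc2oc(CC=O)cc2cc1O[Si](C)(C)C(C)(C)C | intermediate
10 | 2-[6-acetyl-5-(tert-butyldimethylsilyloxy)-1-benzofuran-2-yl]acetic acid | CC(=O)c1cc2oc(CC(=O)O)cc2cc1O[Si](C)(C)C(C)(C)C | intermediate
11 | 4-bromo-2-methoxyphenol | COc1cc(Br)ccc1O | starting material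
12 | (4-bromo-2-methoxyphenoxy)(tert-butyl)dimethylsilane | COc1cc(Br)ccc1O[Si](C)(C)C(C)(C)C | intermediate
13 | (2,2-dimethyl-1,3-dioxan-5-yl)methanol | CC1(C)OCC(CO)CO1 | starting material
14 | 2,2-dimethyl-1,3-dioxane-5-carbaldehyde | CC1(C)OCC(C=O)CO1 | intermediate
15 | [4-(tert-butyldimethylsilyloxy)-3-methoxyphenyl]magnesium bromide (formed in the flask) | COc1cc([Mg]Br)ccc1O[Si](C)(C)C(C)(C)C | intermediate
16 | rac-[4-(tert-butyldimethylsilyloxy)-3-methoxyphenyl](2,2-dimethyl-1,3-dioxan-5-yl)methanol | COc1cc(C(O)C2COC(C)(C)OC2)ccc1O[Si](C)(C)C(C)(C)C | intermediate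
17 | [4-(tert-butyldimethylsilyloxy)-3-methoxyphenyl](2,2-dimethyl-1,3-dioxan-5-yl)methanone | COc1cc(C(=O)C2COC(C)(C)OC2)ccc1O[Si](C)(C)C(C)(C)C | intermediate
18 | (R)-[4-(tert-butyldimethylsilyloxy)-3-methoxyphenyl](2,2-dimethyl-1,3-dioxan-5-yl)methanol | COc1cc([C@H](O)C2COC(C)(C)OC2)ccc1O[Si](C)(C)C(C)(C)C | intermediate
19 | (R)-[4-(TBSO)-3-methoxyphenyl](2,2-dimethyl-1,3-dioxan-5-yl)methyl 2-[6-acetyl-5-(TBSO)-1-benzofuran-2-yl]acetate | COc1cc([C@H](OC(=O)Cc2cc3cc(O[Si](C)(C)C(C)(C)C)c(C(C)=O)cc3o2)C2COC(C)(C)OC2)ccc1O[Si](C)(C)C(C)(C)C | intermediate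
20 | (R)-1-[4-(TBSO)-3-methoxyphenyl]-3-hydroxy-2-(hydroxymethyl)propyl 2-[6-acetyl-5-(TBSO)-1-benzofuran-2-yl]acetate | COc1cc([C@H](OC(=O)Cc2cc3cc(O[Si](C)(C)C(C)(C)C)c(C(C)=O)cc3o2)C(CO)CO)ccc1O[Si](C)(C)C(C)(C)C | intermediate
21 | (R)-[4-(TBSO)-3-methoxyphenyl](2-oxo-1,3,2-dioxathian-5-yl)methyl 2-[6-acetyl-5-(TBSO)-1-benzofuran-2-yl]acetate, cyclic sulfite (formed in the flask) | COc1cc([C@H](OC(=O)Cc2cc3cc(O[Si](C)(C)C(C)(C)C)c(C(C)=O)cc3o2)C2COS(=O)OC2)ccc1O[Si](C)(C)C(C)(C)C | intermediate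
22 | (R)-[4-(TBSO)-3-methoxyphenyl](2,2-dioxo-1,3,2-dioxathian-5-yl)methyl 2-[6-acetyl-5-(TBSO)-1-benzofuran-2-yl]acetate, cyclic sulfate (precursor of the key step) | COc1cc([C@H](OC(=O)Cc2cc3cc(O[Si](C)(C)C(C)(C)C)c(C(C)=O)cc3o2)C2COS(=O)(=O)OC2)ccc1O[Si](C)(C)C(C)(C)C | intermediate
23 | sodium ester enolate of 22 (formed in the flask) | COc1cc([C@H](OC([O-])=Cc2cc3cc(O[Si](C)(C)C(C)(C)C)c(C(C)=O)cc3o2)C2COS(=O)(=O)OC2)ccc1O[Si](C)(C)C(C)(C)C.[Na+] | intermediate
24 | sodium [(2R,3S)-5-[6-acetyl-5-(TBSO)-1-benzofuran-2-yl]-2-[4-(TBSO)-3-methoxyphenyl]-6-oxooxan-3-yl]methyl sulfate, 2,3-trans, both C5 epimers (product of the key step) | COc1cc([C@@H]2OC(=O)C(c3cc4cc(O[Si](C)(C)C(C)(C)C)c(C(C)=O)cc4o3)C[C@H]2COS(=O)(=O)[O-])ccc1O[Si](C)(C)C(C)(C)C.[Na+] | intermediate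
25 | (5S,6R)-3-[6-acetyl-5-(TBSO)-1-benzofuran-2-yl]-5-(hydroxymethyl)-6-[4-(TBSO)-3-methoxyphenyl]oxan-2-one | COc1cc([C@@H]2OC(=O)C(c3cc4cc(O[Si](C)(C)C(C)(C)C)c(C(C)=O)cc4o3)C[C@H]2CO)ccc1O[Si](C)(C)C(C)(C)C | intermediate
26 | (5S,6R)-3-[6-(1-hydroxyethyl)-5-(TBSO)-1-benzofuran-2-yl]-5-(hydroxymethyl)-6-[4-(TBSO)-3-methoxyphenyl]oxan-2-ol | COc1cc([C@@H]2OC(O)C(c3cc4cc(O[Si](C)(C)C(C)(C)C)c(C(C)O)cc4o3)C[C@H]2CO)ccc1O[Si](C)(C)C(C)(C)C | intermediate
27 | (5S,6R)-3-[6-acetyl-5-(TBSO)-1-benzofuran-2-yl]-5-(hydroxymethyl)-6-[4-(TBSO)-3-methoxyphenyl]oxan-2-ol | COc1cc([C@@H]2OC(O)C(c3cc4cc(O[Si](C)(C)C(C)(C)C)c(C(C)=O)cc4o3)C[C@H]2CO)ccc1O[Si](C)(C)C(C)(C)C | intermediate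
28 | [(2R,3S)-6-acetoxy-5-[6-acetyl-5-(TBSO)-1-benzofuran-2-yl]-2-[4-(TBSO)-3-methoxyphenyl]oxan-3-yl]methyl acetate | COc1cc([C@@H]2OC(OC(C)=O)C(c3cc4cc(O[Si](C)(C)C(C)(C)C)c(C(C)=O)cc4o3)C[C@H]2COC(C)=O)ccc1O[Si](C)(C)C(C)(C)C | intermediate
29 | [(2R,3S)-5-[5-(TBSO)-6-[1-(trimethylsilyloxy)ethenyl]-1-benzofuran-2-yl]-2-[4-(TBSO)-3-methoxyphenyl]-3,4-dihydro-2H-pyran-3-yl]methyl acetate (formed in the flask) | COc1cc([C@@H]2OC=C(c3cc4cc(O[Si](C)(C)C(C)(C)C)c(C(=C)O[Si](C)(C)C)cc4o3)C[C@H]2COC(C)=O)ccc1O[Si](C)(C)C(C)(C)C | intermediate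
30 | [(2R,3S)-5-[6-acetyl-5-(TBSO)-1-benzofuran-2-yl]-2-[4-(TBSO)-3-methoxyphenyl]-3,4-dihydro-2H-pyran-3-yl]methyl acetate | COc1cc([C@@H]2OC=C(c3cc4cc(O[Si](C)(C)C(C)(C)C)c(C(C)=O)cc4o3)C[C@H]2COC(C)=O)ccc1O[Si](C)(C)C(C)(C)C | intermediate
31 | propolis-benzofuran A, [(2R,3S)-5-(6-acetyl-5-hydroxy-1-benzofuran-2-yl)-2-(4-hydroxy-3-methoxyphenyl)-3,4-dihydro-2H-pyran-3-yl]methyl acetate | COc1cc([C@@H]2OC=C(c3cc4cc(O)c(C(C)=O)cc4o3)C[C@H]2COC(C)=O)ccc1O | target

Total step count: 20. Longest linear sequence: 15 steps (steps 1 to 5, then 11 to 20).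

Steps most likely to fail

Step 14. The enolate may alkylate through oxygen (the sulfate is a hard leaving group, giving a six-membered cyclic ketene acetal), attack the other arm (2,3-cis lactone) or react between molecules. The fallback removes the choice between arms and uses a soft electrophile. It sets out from diol 20: TESCl (1 equiv) and imidazole in CH2Cl2 at −40 °C should give the two mono-silyl ethers, the (1R,2S) triethylsilyl ether F1 and its (1R,2R) diastereomer F2, separable by chromatography, with F2 returned to 20 by AcOH/THF/H2O. I2, PPh3 and imidazole (Appel-type) convert F1 into the primary iodide F3. NaN(SiMe3)2 in THF at −78 °C gives the sodium enolate F4, which closes by C-alkylation to the silyloxymethyl lactone F5, the C3 configuration now being fixed by which arm carries iodine (the isomer giving the 2,3-trans lactone is carried on). AcOH/THF/H2O removes the triethylsilyl group and the route is rejoined at 25.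

Step 13. RuO4 may over-oxidise the electron-rich C2=C3 bond of the benzofuran once the sulfite is consumed, and the acyl group may migrate to a primary hydroxyl before the sulfite ring closes. The fallback builds the cyclic sulfate before the benzofuran is attached. It sets out from alcohol 18: 2,2,2-trichloroethyl chloroformate and pyridine give the carbonate F6, AcOH/THF/H2O the diol F7, SOCl2/pyridine the cyclic sulfite F8, and RuCl3/NaIO4 the cyclic sulfate F9. Zinc dust in THF/aq. KH2PO4 then frees the hydroxy cyclic sulfate F10, which is esterified with acid 10 (DCC, cat. DMAP, 0 °C), and the route is rejoined at 22.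

Step 10. Hydride transfer may be slow and poorly face-selective because the ketone is electron-rich and branched at the α-carbon. The fallback replaces transfer hydrogenation by a stoichiometric borane reduction with a different control element. It sets out from ketone 17: Corey–Bakshi–Shibata reduction with (S)-2-methyl-CBS-oxazaborolidine and BH3·SMe2 in THF at −20 °C, the aryl group acting as the large substituent, should give the same (R)-alcohol 18, where the route is rejoined; no new compound is made.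

Further compounds
F1 | step 14 | (1R,2S)-1-[4-(TBSO)-3-methoxyphenyl]-3-hydroxy-2-[(triethylsilyloxy)methyl]propyl 2-[6-acetyl-5-(TBSO)-1-benzofuran-2-yl]acetate | COc1cc([C@H](OC(=O)Cc2cc3cc(O[Si](C)(C)C(C)(C)C)c(C(C)=O)cc3o2)[C@@H](CO)CO[Si](CC)(CC)CC)ccc1O[Si](C)(C)C(C)(C)C
F2 | step 14 | (1R,2R)-1-[4-(TBSO)-3-methoxyphenyl]-3-hydroxy-2-[(triethylsilyloxy)methyl]propyl 2-[6-acetyl-5-(TBSO)-1-benzofuran-2-yl]acetate | COc1cc([C@H](OC(=O)Cc2cc3cc(O[Si](C)(C)C(C)(C)C)c(C(C)=O)cc3o2)[C@H](CO)CO[Si](CC)(CC)CC)ccc1O[Si](C)(C)C(C)(C)C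
F3 | step 14 | (1R,2S)-1-[4-(TBSO)-3-methoxyphenyl]-3-iodo-2-[(triethylsilyloxy)methyl]propyl 2-[6-acetyl-5-(TBSO)-1-benzofuran-2-yl]acetate | COc1cc([C@H](OC(=O)Cc2cc3cc(O[Si](C)(C)C(C)(C)C)c(C(C)=O)cc3o2)[C@@H](CI)CO[Si](CC)(CC)CC)ccc1O[Si](C)(C)C(C)(C)C
F4 | step 14 | sodium ester enolate of F3 | COc1cc([C@H](OC([O-])=Cc2cc3cc(O[Si](C)(C)C(C)(C)C)c(C(C)=O)cc3o2)[C@@H](CI)CO[Si](CC)(CC)CC)ccc1O[Si](C)(C)C(C)(C)C.[Na+]
F5 | step 14 | (5S,6R)-3-[6-acetyl-5-(TBSO)-1-benzofuran-2-yl]-6-[4-(TBSO)-3-methoxyphenyl]-5-[(triethylsilyloxy)methyl]oxan-2-one | COc1cc([C@@H]2OC(=O)C(c3cc4cc(O[Si](C)(C)C(C)(C)C)c(C(C)=O)cc4o3)C[C@H]2CO[Si](CC)(CC)CC)ccc1O[Si](C)(C)C(C)(C)C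
F6 | step 13 | (R)-[4-(TBSO)-3-methoxyphenyl](2,2-dimethyl-1,3-dioxan-5-yl)methyl 2,2,2-trichloroethyl carbonate | COc1cc([C@H](OC(=O)OCC(Cl)(Cl)Cl)C2COC(C)(C)OC2)ccc1O[Si](C)(C)C(C)(C)C
F7 | step 13 | (R)-1-[4-(TBSO)-3-methoxyphenyl]-3-hydroxy-2-(hydroxymethyl)propyl 2,2,2-trichloroethyl carbonate | COc1cc([C@H](OC(=O)OCC(Cl)(Cl)Cl)C(CO)CO)ccc1O[Si](C)(C)C(C)(C)C
F8 | step 13 | (R)-[4-(TBSO)-3-methoxyphenyl](2-oxo-1,3,2-dioxathian-5-yl)methyl 2,2,2-trichloroethyl carbonate | COc1cc([C@H](OC(=O)OCC(Cl)(Cl)Cl)C2COS(=O)OC2)ccc1O[Si](C)(C)C(C)(C)C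
F9 | step 13 | (R)-[4-(TBSO)-3-methoxyphenyl](2,2-dioxo-1,3,2-dioxathian-5-yl)methyl 2,2,2-trichloroethyl carbonate | COc1cc([C@H](OC(=O)OCC(Cl)(Cl)Cl)C2COS(=O)(=O)OC2)ccc1O[Si](C)(C)C(C)(C)C
F10 | step 13 | (R)-[4-(TBSO)-3-methoxyphenyl](2,2-dioxo-1,3,2-dioxathian-5-yl)methanol | COc1cc([C@H](O)C2COS(=O)(=O)OC2)ccc1O[Si](C)(C)C(C)(C)C
F0 | step 10 | none | none
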